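**Strategy**

The target is the ferulate of (2S,13R)-labd-7-ene-2,15-diol (labdane numbering; ring A = C1–C5, C10; ring B = C5–C10). Everything rests on the C9–C10 bond of ring B: the C7=C8 alkene beside quaternary C10 is the footprint of a C10 cation captured by a C8=C9 alkene. A ring-A cyclohexene with a tetrasubstituted C5=C10 alkene, the C2 oxygen and the C4 gem-dimethyl group, tethered through C6–C7 to an (E)-C8=C9 alkene, is protonated at C5; attack of C9 on C10 and loss of H-7 close ring B and set C5, C9 and C10 from the C2 stereocentre. The precursor comes from (4R,6R)-actinol and (R)-citronellol by B-alkyl Suzuki coupling.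

Key step: step 7

Assumption: (4R,6R)-actinol 1, the industrial zeaxanthin building block, is taken as a purchasable chiral-pool ketone; labdane numbering is used for all later intermediates.

**Route**

Step 1
Reactants: 1 (4R,6R)-4-hydroxy-2,2,6-trimethylcyclohexan-1-one
Product: 2 (1R,3R)-3,5,5-trimethyl-4-oxocyclohexyl pivalate
Conditions: PivCl, pyridine, DMAP (cat.), CH2Cl2, 0 °C to rt
Reagents that add atoms: pivaloyl chloride, CC(C)(C)C(Cl)=O
Why: DMAP-catalysed acylation (nucleophilic acyl substitution) of the secondary alcohol; the pivalate has no α-hydrogen, so it survives the enolate chemistry of step 2, and as an acyl group it later keeps the C2 oxygen from assisting fragmentation of the C10 cation; no stereocentre is touched.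

Step 2
Reactants: 2 (1R,3R)-3,5,5-trimethyl-4-oxocyclohexyl pivalate
Product: 3 (1R)-3,5,5-trimethyl-4-(trifluoromethanesulfonyloxy)cyclohex-3-en-1-yl pivalate
Conditions: KN(SiMe3)2, THF, −78 °C; then PhNTf2, −78 to 0 °C
Reagents that add atoms: N-phenylbis(trifluoromethanesulfonimide), O=S(=O)(N(c1ccccc1)S(=O)(=O)C(F)(F)F)C(F)(F)F
Why: Enolate O-triflation: the ketone has a single α-hydrogen, so deprotonation can give only the tetrasubstituted enolate and hence one enol triflate; the methyl-bearing stereocentre is erased on purpose and the carbinol centre, the future C2, is untouched.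

Step 3
Reactants: 4 (R)-citronellol
Product: 5 (3R)-3,7-dimethyloct-6-en-1-yl pivalate
Conditions: PivCl, pyridine, DMAP (cat.), CH2Cl2, 0 °C to rt
Reagents that add atoms: pivaloyl chloride, CC(C)(C)C(Cl)=O
Why: DMAP-catalysed acylation of the primary alcohol; the ester masks the C15 oxygen through the oxidation, ylide, palladium and superacid steps, and C13 is untouched.

Step 4
Reactants: 5 (3R)-3,7-dimethyloct-6-en-1-yl pivalate
Product: 7 (3R,6E)-3,7-dimethyl-8-oxooct-6-en-1-yl pivalate, via allylic alcohol 6 (not isolated)
Conditions: SeO2 (1.2 equiv), 95% EtOH, reflux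
Reagents that add atoms: selenium dioxide, O=[Se]=O
Why: Riley allylic oxidation (ene reaction, then [2,3]-sigmatropic shift) attacks the (E)-methyl group of the trisubstituted alkene and carries the allylic alcohol on to the enal, which fixes the E geometry that later defines C9.

Step 5
Reactants: 7 (3R,6E)-3,7-dimethyl-8-oxooct-6-en-1-yl pivalate
Product: 8 (3R,6E)-3,7-dimethylnona-6,8-dien-1-yl pivalate
Conditions: Ph3PCH3Br, KOtBu, THF, 0 °C
Reagents that add atoms: methyltriphenylphosphonium bromide, C[P+](c1ccccc1)(c1ccccc1)c1ccccc1.[Br-]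
Why: Wittig methylenation of an unhindered, non-enolizable enal; the trisubstituted alkene keeps its E geometry and the hindered pivalate should not be attacked by the ylide at 0 °C.

Step 6
Reactants: 8 (3R,6E)-3,7-dimethylnona-6,8-dien-1-yl pivalate; 3 (1R)-3,5,5-trimethyl-4-(trifluoromethanesulfonyloxy)cyclohex-3-en-1-yl pivalate
Product: 10 (1R)-4-[(3E,7R)-3,7-dimethyl-9-(pivaloyloxy)non-3-en-1-yl]-3,5,5-trimethylcyclohex-3-en-1-yl pivalate, via B-alkyl-9-BBN borane 9 (not isolated)
Conditions: 9-BBN, THF, 0 °C to rt; then 3, PdCl2(dppf) (cat.), AsPh3, Cs2CO3, DMF/H2O, 50 °C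
Reagents that add atoms: none
Why: Anti-Markovnikov hydroboration with 9-BBN should take place at the monosubstituted terminus of the diene and leave the trisubstituted alkene untouched, and B-alkyl Suzuki–Miyaura coupling of the borane with the enol triflate forms the C5–C6 bond without affecting either stereocentre or the alkene geometry.

Step 7
Reactants: 10 (1R)-4-[(3E,7R)-3,7-dimethyl-9-(pivaloyloxy)non-3-en-1-yl]-3,5,5-trimethylcyclohex-3-en-1-yl pivalate
Product: 11 (2S,5S,9S,10S,13R)-labd-7-ene-2,15-diyl dipivalate
Conditions: ClSO3H (5 equiv), 2-nitropropane, −78 °C; then Et3N, aq. NaHCO3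
Reagents that add atoms: none
Why: Protonation of the tetrasubstituted C5=C10 alkene at C5 gives the tertiary C10 cation, C9 of the (E)-C8=C9 alkene attacks it in a 6-endo-trig cation–olefin closure of ring B, and the tertiary C8 cation loses the axial H-7 to leave the C7=C8 alkene. The closest known reaction type is the superacid-mediated cyclization of monocyclic (β-cyclogeranyl-type) and open-chain polyprenyl esters to trans-decalins with a trisubstituted ring alkene. C5 is set by axial delivery of the proton to the α face of the ring-A half-chair in which the C2 pivaloyloxy group is pseudo-equatorial (the other half-chair would place it 1,3-diaxial to a C4 methyl), so that H-5 becomes cis to the C2 oxygen, and reversible protonation lets the epimeric cation return to the alkene. C10 is set by closure through a chair-like transition state with the chain equatorial on C5 and C9 approaching the α face of the cation, away from the axial C4 methyl, which gives the trans ring fusion with the C10 methyl axial. C9 follows from the E geometry of the C8=C9 alkene, which places C11 equatorial in that chair. The step needs initiation at the ring alkene, one face at C5 and proton loss toward C7: the first is secured because cations at C8 or C5 could close only four-membered rings or five-membered rings in a 5-endo mode, the second by the C2 stereocentre, the third by the kinetic preference of such C8 cations for the endocyclic trisubstituted alkene, while the acyl group keeps the C2 oxygen from triggering Grob-type cleavage of C1–C2.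

Step 8
Reactants: 11 (2S,5S,9S,10S,13R)-labd-7-ene-2,15-diyl dipivalate
Product: 12 (2S,5S,9S,10S,13R)-labd-7-ene-2,15-diol
Conditions: LiAlH4, THF, 0 °C to rt; then H2O, aq. NaOH
Reagents that add atoms: none
Why: Hydride reduction of both pivalates gives the diol and neopentyl alcohol; the isolated trisubstituted alkene and all stereocentres are inert to LiAlH4.

Step 9
Reactants: 12 (2S,5S,9S,10S,13R)-labd-7-ene-2,15-diol; 13 (E)-ferulic acid
Product: 14 (2S,5S,9S,10S,13R)-2-hydroxylabd-7-en-15-yl (E)-ferulate
Conditions: PPh3, DIAD, THF, 0 °C to rt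
Reagents that add atoms: none
Why: Mitsunobu esterification: the primary C15 alcohol forms the oxyphosphonium ion and is displaced by the carboxylate of the more acidic CO2H group rather than by the phenol, whereas SN2 displacement at the secondary C2 carbinol would need attack from the β face, which is blocked by the axial methyl groups on C4 and C10; C15 is not stereogenic and the E-cinnamate is unchanged.

**Compound list**

1 | (4R,6R)-4-hydroxy-2,2,6-trimethylcyclohexan-1-one ((4R,6R)-actinol) | O=C1C(C)(C)C[C@H](O)C[C@H]1C | starting material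
2 | (1R,3R)-3,5,5-trimethyl-4-oxocyclohexyl pivalate | O=C1C(C)(C)C[C@H](OC(=O)C(C)(C)C)C[C@H]1C | intermediate
3 | (1R)-3,5,5-trimethyl-4-(trifluoromethanesulfonyloxy)cyclohex-3-en-1-yl pivalate | CC1=C(OS(=O)(=O)C(F)(F)F)C(C)(C)C[C@H](OC(=O)C(C)(C)C)C1 | intermediate
4 | (R)-citronellol, (3R)-3,7-dimethyloct-6-en-1-ol | OCC[C@H](C)CCC=C(C)C | starting material
5 | (3R)-3,7-dimethyloct-6-en-1-yl pivalate | CC(C)(C)C(=O)OCC[C@H](C)CCC=C(C)C | intermediate
6 | (3R,6E)-8-hydroxy-3,7-dimethyloct-6-en-1-yl pivalate (not isolated) | CC(C)(C)C(=O)OCC[C@H](C)CC/C=C(\C)CO | intermediate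
7 | (3R,6E)-3,7-dimethyl-8-oxooct-6-en-1-yl pivalate | CC(C)(C)C(=O)OCC[C@H](C)CC/C=C(\C)C=O | intermediate
8 | (3R,6E)-3,7-dimethylnona-6,8-dien-1-yl pivalate | CC(C)(C)C(=O)OCC[C@H](C)CC/C=C(\C)C=C | intermediate
9 | (3R,6E)-9-(9-borabicyclo[3.3.1]nonan-9-yl)-3,7-dimethylnon-6-en-1-yl pivalate (not isolated) | CC(C)(C)C(=O)OCC[C@H](C)CC/C=C(\C)CCB1C2CCCC1CCC2 | intermediate
10 | (1R)-4-[(3E,7R)-3,7-dimethyl-9-(pivaloyloxy)non-3-en-1-yl]-3,5,5-trimethylcyclohex-3-en-1-yl pivalate | CC1=C(CC/C(C)=C/CC[C@@H](C)CCOC(=O)C(C)(C)C)C(C)(C)C[C@H](OC(=O)C(C)(C)C)C1 | intermediate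
11 | (2S,5S,9S,10S,13R)-labd-7-ene-2,15-diyl dipivalate (2α-ester, 5α-H, 9α-H, 10β-methyl) | CC(C)(C)C(=O)OCC[C@H](C)CC[C@H]1C(C)=CC[C@H]2C(C)(C)C[C@H](OC(=O)C(C)(C)C)C[C@]12C | intermediate
12 | (2S,5S,9S,10S,13R)-labd-7-ene-2,15-diol | OCC[C@H](C)CC[C@H]1C(C)=CC[C@H]2C(C)(C)C[C@H](O)C[C@]12C | intermediate
13 | (E)-ferulic acid, (E)-3-(4-hydroxy-3-methoxyphenyl)prop-2-enoic acid | COc1cc(/C=C/C(=O)O)ccc1O | starting material
14 | (2S,5S,9S,10S,13R)-2-hydroxylabd-7-en-15-yl (E)-ferulate (CNP0175017.1) | COc1cc(/C=C/C(=O)OCC[C@H](C)CC[C@H]2C(C)=CC[C@H]3C(C)(C)C[C@H](O)C[C@]23C)ccc1O | target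

**Step count and risks**

Total step count: 9. Longest linear sequence: 7 steps (steps 3 to 9, from (R)-citronellol 4); the ring-A branch (steps 1 and 2) joins at step 6.

Steps most likely to fail:

1. Step 7. The remote C2 stereocentre may discriminate the two faces of C5 only weakly during protonation, and proton loss from the C8 cation may not be confined to C7, so that diastereomeric decalins and alkene regioisomers would form side by side. The fallback sets out from 10 and comes back at 11, and moves the stereochemical burden from the substrate to the reagent. Instead of free superacid, 10 would be treated at −78 °C in toluene with a chiral Lewis acid-assisted Brønsted acid, SnCl4 complexed with a 1,1'-bi-2-naphthol monobenzyl ether. The enantiomer whose sense of proton delivery reinforces the C2 bias would be chosen after trying both. The proton is then delivered to C5 by a tin-bound chiral phenol, and the weakly basic tin phenoxide of the same ion pair should take H-7. This fallback makes no new compound (F0).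

2. Step 6. Transmetalation of the B-alkyl borane to the hindered, tetrasubstituted alkenylpalladium intermediate may be slow, so that β-hydride elimination, protodeboronation and triflate hydrolysis compete; hydroboration of the conjugated diene may also be incompletely chemoselective. The fallback sets out from 8 and comes back at 10, and replaces the boron nucleophile by a zinc one made in a separate sequence. Hydroboration of 8 with 9-BBN and oxidative work-up (NaOH, H2O2) would give (3R,6E)-9-hydroxy-3,7-dimethylnon-6-en-1-yl pivalate F1. Appel iodination (I2, PPh3, imidazole, CH2Cl2) would give (3R,6E)-9-iodo-3,7-dimethylnon-6-en-1-yl pivalate F2. Zinc insertion (Zn dust, LiCl, THF) would give [(3E,7R)-3,7-dimethyl-9-(pivaloyloxy)non-3-en-1-yl]zinc iodide F3. Negishi coupling of F3 with triflate 3 (Pd(OAc)2, SPhos, THF/NMP, rt to 50 °C) should then give 10.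

3. Step 9. The free phenol may be alkylated by the activated primary alcohol (aryl ether formation), and discrimination between the two hydroxyl groups may be incomplete at high conversion. The fallback sets out from 12 and 13 and comes back at 14, and replaces the redox condensation by acylation with a phenol-protected acid followed by selective deprotection. Acetylation of 13 (Ac2O, pyridine, then aqueous work-up) would give (E)-4-acetoxy-3-methoxycinnamic acid F4. Steglich esterification of 12 with F4 (EDC·HCl, DMAP cat., CH2Cl2, 0 °C) should acylate only the primary hydroxyl and give (2S,5S,9S,10S,13R)-2-hydroxylabd-7-en-15-yl (E)-4-O-acetylferulate F5. Aminolysis of the aryl acetate alone (pyrrolidine, CH2Cl2, rt) should then give 14.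

**Further compounds**

F0 | step 7 | none | none
F1 | step 6 | (3R,6E)-9-hydroxy-3,7-dimethylnon-6-en-1-yl pivalate | CC(C)(C)C(=O)OCC[C@H](C)CC/C=C(\C)CCO
F2 | step 6 | (3R,6E)-9-iodo-3,7-dimethylnon-6-en-1-yl pivalate | CC(C)(C)C(=O)OCC[C@H](C)CC/C=C(\C)CCI
F3 | step 6 | [(3E,7R)-3,7-dimethyl-9-(pivaloyloxy)non-3-en-1-yl]zinc iodide | CC(C)(C)C(=O)OCC[C@H](C)CC/C=C(\C)CC[Zn]I
F4 | step 9 | (E)-4-acetoxy-3-methoxycinnamic acid | COc1cc(/C=C/C(=O)O)ccc1OC(C)=O
F5 | step 9 | (2S,5S,9S,10S,13R)-2-hydroxylabd-7-en-15-yl (E)-4-O-acetylferulate | COc1cc(/C=C/C(=O)OCC[C@H](C)CC[C@H]2C(C)=CC[C@H]3C(C)(C)C[C@H](O)C[C@]23C)ccc1OC(C)=O
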